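Which flask ends with the most over-reaction product, and how much does each one hold?

| flask | substrate | first nucleophile | second nucleophile | time | remark |
|---|---|---|---|---|---|
| oak | 12 mM | 1.50 equiv (in portions, 3, over 20 d) | 0.800 equiv | 30 d | first portion at the start, last at 20 d |
| ash | 12 mM | 1.50 equiv | 0.800 equiv | 30 d | everything together at the start |
| birch | 12 mM | 1.50 equiv | 0.800 equiv (fed, over 20 d) | 30 d | all else is in the flask from the start; the feed brings no volume worth counting |
| alder | 12 mM | 1.50 equiv (fed, over 20 d) | 0.800 equiv | 30 d | all else is in the flask from the start; the feed brings no volume worth counting |

    first nucleophile + intermediate → target (k1 = 0.14 M⁻¹ s⁻¹)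
    second nucleophile + intermediate → other capture product (k2 = 0.039 M⁻¹ s⁻¹)
    substrate → intermediate (k3 = 5.4 × 10⁻⁶ s⁻¹)
    first nucleophile + target → over-reaction product (k4 = 7.5 × 10⁻⁴ M⁻¹ s⁻¹)

- the flask that comes out highest in amount of over-reaction product, in percent of the substrate charged; "all alike" if 1.5 percentage points covers them all (oak / ash / birch / alder / all alike)
- amount of over-reaction product at the end, in percent of the substrate charged, oak
- amount of over-reaction product at the end, in percent of the substrate charged, ash
- amount of over-reaction product at the end, in percent of the substrate charged, birch
- amount of over-reaction product at the end, in percent of the substrate charged, alder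

**Fast step.** I reckoned alder by hand and got no further. There the second nucleophile as charged removes intermediate at 32.3 d⁻¹, faster than substrate forms it at 0.47 d⁻¹. So I took [intermediate] as settled, with its supply equal to k3[substrate], at first 5.60 mM d⁻¹.

**Early catch.** In alder the feed brings first nucleophile at 0.900 mM d⁻¹, less than that supply, so I took the feed as the cap on the early rate of target formation. Supply falls to the feed rate at 3.92 d, with 1.93 mM of substrate still unreacted. I named feed rate times that time the early catch: 3.53 mM, or 29.4% of the substrate charged. By then I reckoned 3.06 mM of second nucleophile remained. With the selectivity factor k1/k2 of 3.59, capture still consumed first nucleophile at 1.06 d⁻¹, faster than target did at 0.228 d⁻¹.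

**Weak link.** Did the catch really go over? Each over-reaction product costs two first nucleophiles, so alder needed 7.06 mM of its 18.0 mM. Free first nucleophile could pile up from about 7.84 d, and that leaves 1.34% of the target at the end of the feed. So nearly all of it reacts on. I committed to 29.4% for alder, with up to 16.1% more open for the remaining substrate.

**The forecast.** The forecast named ash highest, giving oak 42.5%, ash 70%, birch 59% and alder 33%. Of alder it said “the second nucleophile takes most intermediate”. Its alder figure stood 3.6 percentage points above mine.

**The result.** Ash came out highest at 70.4%, as forecast, with oak at 42.4%, birch at 59.2% and alder at 33.0%. Alder lost the least to over-reaction, yet held 0.306% target at 20.0 d. Its result lies 3.6 points above the early catch, which is 22.4% of the open 16.1%.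

**Second flask.** The early catch has no second-nucleophile term, so for alder's neighbour with 1.40 equiv of second nucleophile it again gave 29.4%. The simulation gave 22.8%, which is 6.6 points lower, with 77.2% other capture product.

(The constants used here belong to no real substance; no experiment stands behind them.)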